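**Assumption:** the SMILES is read as (3R,5R)-5-bromo-3-[(1S,3S,4S)-3-bromo-4-chloro-4-methylcyclohexyl]-3,6-dihydroxy-6-methylheptan-2-one. C3 and C5 of the chain are formed in step 5 without reliable control, so the wanted isomer is separated there.

**Retrosynthetic overview**
1. 15 ⇐ 14: unmask the tertiary carbinol (chloroacetate).
2. Key disconnection C3–C4 together with C5–Br: bromine-atom-transfer radical addition of the tertiary α-acyloxy-α-acyl bromide 13 to 2-methylbut-3-en-2-ol 12.
3. Ring Br/Cl ⇐ cyclohexene 8: anti chlorohydrin → tertiary bromide → 1,2-halogen interchange (diaxial → diequatorial).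
4. α-Acyloxy ketone 8 ⇐ aldehyde 3 + acetyl anion equivalent from ethyl vinyl ether 4.
5. Ring formation: the only ring is made first, by enantioselective Diels–Alder reaction of isoprene 1 and acrolein 2.

**Route**

Step 1
Reactants: 1 isoprene (2-methylbuta-1,3-diene); 2 acrolein (prop-2-enal)
Product: 3 (1S)-4-methylcyclohex-3-ene-1-carbaldehyde
Conditions: (5R)-5-benzyl-2,2,3-trimethylimidazolidin-4-one·HCl (20 mol%), MeCN/H2O 95:5, −10 °C
Reagents that add atoms: none
Why: Iminium-catalysed enantioselective Diels–Alder reaction; the 2-substituted diene gives the 1,4-("para") adduct and the benzyl group of the catalyst shields one face of the acrolein iminium ion, which sets ring C1 as S (the catalyst enantiomer is chosen for this sense; about 85–90% ee expected).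

Step 2
Reactants: 3 (1S)-4-methylcyclohex-3-ene-1-carbaldehyde; 4 ethyl vinyl ether
Product: 8 1-[(1S)-4-methylcyclohex-3-en-1-yl]-2-oxopropyl 2-chloroacetate (both epimers at the acyloxy carbon), via 1-ethoxyvinyllithium 5 (not isolated), via lithium alkoxide adduct 6 (not isolated), via enol ether chloroacetate 7 (not isolated)
Conditions: 4, t-BuLi, THF, −78 → 0 °C; 3, −78 °C; ClCH2COCl, −78 → 0 °C; 0.5 M HCl/THF, 0 °C
Reagents that add atoms: chloroacetyl chloride (O=C(Cl)CCl); water (O)
Why: Acyl-anion-equivalent 1,2-addition (1-ethoxyvinyllithium) is faster than α-deprotonation at −78 °C, so ring C1 is kept; acylation of the alkoxide in the same pot and mild enol-ether hydrolysis give the protected acyloin, whose new carbinol centre is an epimer mixture that is erased when it becomes the planar radical in step 5.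

Step 3
Reactants: 8 1-[(1S)-4-methylcyclohex-3-en-1-yl]-2-oxopropyl 2-chloroacetate
Product: 9 1-[(1S,3R,4R)-3-chloro-4-hydroxy-4-methylcyclohexyl]-2-oxopropyl 2-chloroacetate
Conditions: trichloroisocyanuric acid (0.37 equiv), MeCN/H2O 4:1, 0 °C
Reagents that add atoms: trichloroisocyanuric acid (O=C1N(Cl)C(=O)N(Cl)C(=O)N1Cl); water (O)
Why: Chlorohydrin formation by electrophilic chlorination; Cl+ adds to the face anti to the equatorial side chain and water opens the chloronium ion trans-diaxially at the tertiary carbon (Markovnikov, Fürst–Plattner), which puts Cl at C3 trans and OH at C4 cis to the side chain, while the acylated carbinol cannot add to the chloronium ion.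

Step 4
Reactants: 9 1-[(1S,3R,4R)-3-chloro-4-hydroxy-4-methylcyclohexyl]-2-oxopropyl 2-chloroacetate
Product: 11 1-[(1S,3S,4S)-3-bromo-4-chloro-4-methylcyclohexyl]-2-oxopropyl 2-chloroacetate, via tertiary bromide 10 (not isolated)
Conditions: Me3SiBr (1.5 equiv), CH2Cl2, −20 → 0 °C; then MeNO2, 60 °C
Reagents that add atoms: bromotrimethylsilane (C[Si](C)(C)Br)
Why: SN1 bromination of the tertiary alcohol with anchimeric assistance by the anti chlorine (retention) gives the trans-diaxial bromochloride 10; its thermal 1,2-interchange of vicinal halogens (dyotropic diaxial → diequatorial rearrangement through the bridged ion pair) moves Cl to the tertiary and Br to the secondary carbon with inversion at both, giving the trans-diequatorial (3S,4S) array with Br cis to the side chain, which direct BrCl addition (Br trans to the side chain) would not give.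

Step 5
Reactants: 11 1-[(1S,3S,4S)-3-bromo-4-chloro-4-methylcyclohexyl]-2-oxopropyl 2-chloroacetate; 12 2-methylbut-3-en-2-ol
Product: 14 (3R,5R)-5-bromo-3-[(1S,3S,4S)-3-bromo-4-chloro-4-methylcyclohexyl]-6-hydroxy-6-methyl-2-oxoheptan-3-yl 2-chloroacetate, via tertiary bromide 13 (not isolated)
Conditions: NBS (1.05 equiv), hν, PhCF3, 25 °C; filter; 12 (5 equiv), [Cu(dap)2]Cl (dap = 2,9-bis(4-methoxyphenyl)-1,10-phenanthroline; 1 mol%), 530 nm LED, MeCN, 25 °C
Reagents that add atoms: N-bromosuccinimide (O=C1CCC(=O)N1Br)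
Why: Radical bromination of the captodative C–H, then Kharasch-type bromine-atom-transfer radical addition under monovalent copper photocatalysis: the tertiary α-acyloxy-α-acyl radical adds to the CH2 end of 12 and the secondary adduct radical takes up bromine, so C3–C4 and C5–Br form in one step with the tertiary alcohol already in place; C3 and C5 are created here without dependable substrate control (the ring centres are remote and 1,3-induction across CH2 is weak), so the (3R,5R) isomer 14 is separated from its diastereomers by HPLC.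

Step 6
Reactants: 14 (3R,5R)-5-bromo-3-[(1S,3S,4S)-3-bromo-4-chloro-4-methylcyclohexyl]-6-hydroxy-6-methyl-2-oxoheptan-3-yl 2-chloroacetate
Product: 15 (3R,5R)-5-bromo-3-[(1S,3S,4S)-3-bromo-4-chloro-4-methylcyclohexyl]-3,6-dihydroxy-6-methylheptan-2-one (target)
Conditions: thiourea (3 equiv), NaHCO3, EtOH, 50 °C
Reagents that add atoms: none
Why: Chloroacetate cleavage by the thiourea method (S-alkylation, then cyclisation onto the ester carbonyl) is nearly neutral, so the bromohydrin is not closed to an epoxide, the ring halides are not eliminated and no stereocentre is touched.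

**Compound list**
1 | isoprene (2-methylbuta-1,3-diene) | C=CC(C)=C | starting material
2 | acrolein (prop-2-enal) | C=CC=O | starting material
3 | (1S)-4-methylcyclohex-3-ene-1-carbaldehyde | O=C[C@H]1CCC(C)=CC1 | intermediate
4 | ethyl vinyl ether (ethoxyethene) | C=COCC | starting material
5 | 1-ethoxyvinyllithium | [Li]C(=C)OCC | intermediate
6 | lithium 2-ethoxy-1-[(1S)-4-methylcyclohex-3-en-1-yl]prop-2-en-1-olate | [Li]OC(C(=C)OCC)[C@H]1CCC(C)=CC1 | intermediate
7 | 2-ethoxy-1-[(1S)-4-methylcyclohex-3-en-1-yl]prop-2-en-1-yl 2-chloroacetate | C=C(OCC)C(OC(=O)CCl)[C@H]1CCC(C)=CC1 | intermediate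
8 | 1-[(1S)-4-methylcyclohex-3-en-1-yl]-2-oxopropyl 2-chloroacetate | CC(=O)C(OC(=O)CCl)[C@H]1CCC(C)=CC1 | intermediate
9 | 1-[(1S,3R,4R)-3-chloro-4-hydroxy-4-methylcyclohexyl]-2-oxopropyl 2-chloroacetate | CC(=O)C(OC(=O)CCl)[C@H]1CC[C@@](C)(O)[C@H](Cl)C1 | intermediate
10 | 1-[(1S,3R,4R)-4-bromo-3-chloro-4-methylcyclohexyl]-2-oxopropyl 2-chloroacetate | CC(=O)C(OC(=O)CCl)[C@H]1CC[C@@](C)(Br)[C@H](Cl)C1 | intermediate
11 | 1-[(1S,3S,4S)-3-bromo-4-chloro-4-methylcyclohexyl]-2-oxopropyl 2-chloroacetate | CC(=O)C(OC(=O)CCl)[C@H]1CC[C@](C)(Cl)[C@@H](Br)C1 | intermediate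
12 | 2-methylbut-3-en-2-ol | C=CC(C)(C)O | starting material
13 | 1-bromo-1-[(1S,3S,4S)-3-bromo-4-chloro-4-methylcyclohexyl]-2-oxopropyl 2-chloroacetate | CC(=O)C(Br)(OC(=O)CCl)[C@H]1CC[C@](C)(Cl)[C@@H](Br)C1 | intermediate
14 | (3R,5R)-5-bromo-3-[(1S,3S,4S)-3-bromo-4-chloro-4-methylcyclohexyl]-6-hydroxy-6-methyl-2-oxoheptan-3-yl 2-chloroacetate | CC(=O)[C@@](OC(=O)CCl)(C[C@@H](Br)C(C)(C)O)[C@H]1CC[C@](C)(Cl)[C@@H](Br)C1 | intermediate
15 | (3R,5R)-5-bromo-3-[(1S,3S,4S)-3-bromo-4-chloro-4-methylcyclohexyl]-3,6-dihydroxy-6-methylheptan-2-one | CC(=O)[C@@](O)(C[C@@H](Br)C(C)(C)O)[C@H]1CC[C@](C)(Cl)[C@@H](Br)C1 | target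

**Total step count:** 6. **Longest linear sequence:** 6 (from 1 and 2).

**Steps most likely to fail, with fallbacks**

Step 5 (radical key step). The hindered tertiary radical may add slowly to an unactivated alkene, bromide 13 can lose HBr, and there is no dependable control at C3 or C5, so up to four diastereomers can form. The fallback sets out from bromide 13. A radical chain allyl transfer with allyl ethyl sulfone (Et3B/air, 25 °C) gives (3R)-3-[(1S,3S,4S)-3-bromo-4-chloro-4-methylcyclohexyl]-2-oxohex-5-en-3-yl 2-chloroacetate F1 together with its C3 epimer. Cross-metathesis with 2-methylbut-2-ene, using the second-generation Grubbs catalyst (H2IMes)(PCy3)Cl2Ru=CHPh, turns the allyl into a prenyl group and gives (3R)-3-[(1S,3S,4S)-3-bromo-4-chloro-4-methylcyclohexyl]-6-methyl-2-oxohept-5-en-3-yl 2-chloroacetate F2. NBS in wet THF then forms the bromohydrin. Here the ketone carbonyl can open the bromonium ion through a six-membered oxocarbenium ion, which offers 1,3-control of C5 that the atom-transfer step lacks. The sequence comes back to the route at 14.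

Step 4 (bromide formation and halogen interchange). The tertiary cation may be captured on the wrong face, giving a cis bromochloride that cannot interchange. HBr may be lost, the interchange may stop short of completion, and the acyloin ester may shift its acyl group. The fallback sets out from alkene 8. Epoxidation with 3-chloroperbenzoic acid and separation of the epoxide trans to the side chain gives 1-[(1R,3S,6S)-6-methyl-7-oxabicyclo[4.1.0]heptan-3-yl]-2-oxopropyl 2-chloroacetate F3. HBr opens it trans-diaxially at the tertiary carbon to 1-[(1S,3R,4R)-4-bromo-3-hydroxy-4-methylcyclohexyl]-2-oxopropyl 2-chloroacetate F4. With SOCl2/pyridine the chlorosulfite leaves with participation of the anti bromine, and chloride opens the bromonium ion at the tertiary carbon. Attack at the secondary carbon would give 10, which feeds the same interchange. The sequence comes back to the route at 11.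

Step 3 (chlorohydrin). Ene-type allylic chlorination of the trisubstituted alkene and α-chlorination of the ketone can compete. The fallback sets out from alkene 8. NBS in aqueous THF gives the trans-diaxial bromohydrin 1-[(1S,3R,4R)-3-bromo-4-hydroxy-4-methylcyclohexyl]-2-oxopropyl 2-chloroacetate F5. Ag2O closes it to the epoxide cis to the side chain, 1-[(1S,3S,6R)-6-methyl-7-oxabicyclo[4.1.0]heptan-3-yl]-2-oxopropyl 2-chloroacetate F6. HCl in ether at −20 °C opens this epoxide trans-diaxially at the secondary carbon. The sequence comes back to the route at 9.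

Further compounds
F1 | step 5 | (3R)-3-[(1S,3S,4S)-3-bromo-4-chloro-4-methylcyclohexyl]-2-oxohex-5-en-3-yl 2-chloroacetate | CC(=O)[C@@](OC(=O)CCl)(CC=C)[C@H]1CC[C@](C)(Cl)[C@@H](Br)C1
F2 | step 5 | (3R)-3-[(1S,3S,4S)-3-bromo-4-chloro-4-methylcyclohexyl]-6-methyl-2-oxohept-5-en-3-yl 2-chloroacetate | CC(=O)[C@@](OC(=O)CCl)(CC=C(C)C)[C@H]1CC[C@](C)(Cl)[C@@H](Br)C1
F3 | step 4 | 1-[(1R,3S,6S)-6-methyl-7-oxabicyclo[4.1.0]heptan-3-yl]-2-oxopropyl 2-chloroacetate | CC(=O)C(OC(=O)CCl)[C@H]1CC[C@]2(C)O[C@@H]2C1
F4 | step 4 | 1-[(1S,3R,4R)-4-bromo-3-hydroxy-4-methylcyclohexyl]-2-oxopropyl 2-chloroacetate | CC(=O)C(OC(=O)CCl)[C@H]1CC[C@@](C)(Br)[C@H](O)C1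
F5 | step 3 | 1-[(1S,3R,4R)-3-bromo-4-hydroxy-4-methylcyclohexyl]-2-oxopropyl 2-chloroacetate | CC(=O)C(OC(=O)CCl)[C@H]1CC[C@@](C)(O)[C@H](Br)C1
F6 | step 3 | 1-[(1S,3S,6R)-6-methyl-7-oxabicyclo[4.1.0]heptan-3-yl]-2-oxopropyl 2-chloroacetate | CC(=O)C(OC(=O)CCl)[C@H]1CC[C@@]2(C)O[C@H]2C1
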